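**Retrosynthetic overview**
1. Target 17 comes from alcohol 16 and silyl ether 15 by acetylation and desilylation; 15 comes from 4-hydroxy-2-pyranone 13 by methylation of the C2 carbonyl oxygen.
2. Feature used: ring atoms O1–C2(=O)–C3(CH3) are a propionate ester of the C6 enol oxygen, and C4 with C5=C6 is the ester carbonyl of a (Z)-β-acyloxy-α-methylacrylate. The single ring is therefore closed last at the C3–C4 carbon–carbon bond and not at O1.
3. 13 comes from enol ester 10 by intramolecular Claisen condensation; 10 comes from β-keto ester 7 and propionyl chloride 8 by O-acylation of the chelated enolate.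
4. 7 comes from acid 3 and methyl propionate 4 by crossed Claisen condensation through the imidazolide; 3 comes from 12-hydroxydodecanoic acid 1.

Key step: step 4

Remark: the target has no stereocentre, so the only stereochemical element is the Z geometry of enol ester 10. The chain hydroxyl is carried as a tert-butyldiphenylsilyl ether because it must pass a lithium amide and later the triflic acid of the methylation.

Step 1
Reactants: 1 12-hydroxydodecanoic acid
Product: 3 12-[(tert-butyldiphenylsilyl)oxy]dodecanoic acid, via bis-silyl compound 2 (not isolated)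
Conditions: TBDPSCl (2.3 equiv), imidazole, DMF, rt; then K2CO3, THF/H2O, rt; 1 M HCl to pH 4, 0 °C
Reagents that add atoms: tert-butyldiphenylsilyl chloride, CC(C)(C)[Si](Cl)(c1ccccc1)c1ccccc1
Why: Imidazole-promoted silylation covers both the hydroxyl and the carboxyl group, and the silyl ester, far more labile than the primary silyl ether, should be hydrolysed selectively by aqueous carbonate (standard protection of a hydroxy acid).

Step 2
Reactants: 3 12-[(tert-butyldiphenylsilyl)oxy]dodecanoic acid; 4 methyl propionate
Product: 7 methyl 14-[(tert-butyldiphenylsilyl)oxy]-2-methyl-3-oxotetradecanoate (racemic at C2), via acyl imidazolide 5 (not isolated), via lithium enolate 6 (not isolated)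
Conditions: 1,1'-carbonyldiimidazole (1.1 equiv), THF, rt; added to 4 (3.5 equiv) + LiN(iPr)2 (3.5 equiv), THF, −78 → −40 °C; 1 M HCl, 0 °C
Reagents that add atoms: none
Why: Crossed Claisen condensation of an acyl imidazolide with a lithium ester enolate, in which the excess enolate absorbs the imidazole N–H and stores the β-keto ester as its enolate so that no second addition occurs; the C2 stereocentre forms racemic and is erased in step 3.

Step 3
Reactants: 7 methyl 14-[(tert-butyldiphenylsilyl)oxy]-2-methyl-3-oxotetradecanoate; 8 propionyl chloride
Product: 10 methyl (Z)-14-[(tert-butyldiphenylsilyl)oxy]-2-methyl-3-(propanoyloxy)tetradec-2-enoate, via sodium enolate 9 (not isolated)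
Conditions: NaH (1.1 equiv), Et2O, 0 °C; then 8 (1.15 equiv), −20 → 0 °C
Reagents that add atoms: none
Why: O-Acylation of a β-keto ester enolate by an acid chloride is a standard route to enol esters, and in diethyl ether the sodium ion should bridge the two oxygens of 9 so that the enolate oxygen is acylated while held cis to CO2Me, which gives the Z alkene; the α-methyl group hinders acylation at the fully substituted carbon, and a magnesium chelate is avoided because it steers acid chlorides to carbon.

Step 4
Reactants: 10 methyl (Z)-14-[(tert-butyldiphenylsilyl)oxy]-2-methyl-3-(propanoyloxy)tetradec-2-enoate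
Product: 13 6-{11-[(tert-butyldiphenylsilyl)oxy]undecyl}-4-hydroxy-3,5-dimethyl-2H-pyran-2-one, via lithium ester enolate 11 (not isolated), via lithium pyranolate 12 (not isolated)
Conditions: LiN(SiMe3)2 (2.5 equiv), THF, −78 °C, slow addition of 10 (high dilution), −78 → −30 °C; then 1 M HCl to pH 2, 0 °C
Reagents that add atoms: none
Why: Proposed new method: LiN(SiMe3)2 should deprotonate the propionate CH2 of the enol ester, and the enolate carbon (the future C3) should add to the methyl ester carbonyl (the future C4) that the Z double bond C5=C6 holds cis to it, after which loss of methoxide and immediate deprotonation of the 3H-pyran-2,4-dione to the 4-oxidopyranone 12 make the C3–C4 bond formation irreversible (intramolecular Claisen, that is Dieckmann-type, condensation). The closest known reaction types are the base-mediated cyclisation of methyl O-acylsalicylates to 3-substituted 4-hydroxycoumarins, which is the benzo-fused counterpart, the Lacey–Dieckmann closure of O-acyl α-hydroxy esters to tetronic acids and the Baker–Venkataraman acyl transfer, whereas an acyclic β-acyloxyacrylate has not been closed in this way. The single ring is closed in a 6-exo-trig mode and no stereocentre is formed, the enolate geometry being lost in the aromatic product. The step needs enolisation at the propionate CH2 and not at the allylic chain CH2 on C6, which is vinylogously acidic but lies trans to the ester carbonyl where a lithium amide removes protons slowly, while C5 carries no hydrogen at all. It also needs ring closure to outrun E1cB expulsion of the keto ester enolate with loss of methylketene, for which the low temperature, the lithium counter-ion, the six-membered transition state fixed by the Z alkene and the twist of the ester out of the alkene plane (which turns its π* towards C3) are relied on. Slow addition of 10 to an excess of base should keep un-enolised enol ester away from the LiOMe that is set free.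

Step 5
Reactants: 13 6-{11-[(tert-butyldiphenylsilyl)oxy]undecyl}-4-hydroxy-3,5-dimethyl-2H-pyran-2-one
Product: 15 6-{11-[(tert-butyldiphenylsilyl)oxy]undecyl}-2-methoxy-3,5-dimethyl-4H-pyran-4-one, via pyrylium triflate 14 (not isolated)
Conditions: MeOTf (1.5 equiv), CH2Cl2, 0 °C → rt; then sat. aq. NaHCO3
Reagents that add atoms: methyl trifluoromethanesulfonate, COS(=O)(=O)C(F)(F)F
Why: Methyl triflate is a hard electrophile that should alkylate the neutral 4-hydroxy-2-pyranone at its most basic site, the C2 carbonyl oxygen, to the aromatic pyrylium salt 14, which bicarbonate deprotonates at the 4-hydroxyl to the 2-methoxy-4-pyranone (known O-alkylation of 4-hydroxy-2-pyranones by methyl triflate or methyl fluorosulfonate); the cationic salt is shielded from a second methylation and the bulky silyl ether should withstand the acidic medium.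

Step 6
Reactants: 15 6-{11-[(tert-butyldiphenylsilyl)oxy]undecyl}-2-methoxy-3,5-dimethyl-4H-pyran-4-one
Product: 16 6-(11-hydroxyundecyl)-2-methoxy-3,5-dimethyl-4H-pyran-4-one
Conditions: Bu4NF (1.5 equiv), AcOH (1.5 equiv), THF, rt
Reagents that add atoms: none
Why: Fluoride-induced cleavage of the silyl ether driven by Si–F bond formation, buffered with acetic acid so that neither fluoride nor the alkoxide attacks the methoxypyranone, which is a vinylogous carbonate.

Step 7
Reactants: 16 6-(11-hydroxyundecyl)-2-methoxy-3,5-dimethyl-4H-pyran-4-one
Product: 17 11-(6-methoxy-3,5-dimethyl-4-oxo-4H-pyran-2-yl)undecyl acetate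
Conditions: Ac2O, pyridine, DMAP (cat.), CH2Cl2, 0 °C → rt
Reagents that add atoms: acetic anhydride, CC(=O)OC(C)=O
Why: DMAP-catalysed acetylation of the only hydroxyl group, a primary alcohol, under mild basic conditions that the methoxypyranone should tolerate.

**Compound list**
1 | 12-hydroxydodecanoic acid | OCCCCCCCCCCCC(=O)O | starting material
2 | tert-butyldiphenylsilyl 12-[(tert-butyldiphenylsilyl)oxy]dodecanoate | CC(C)(C)[Si](c1ccccc1)(c1ccccc1)OC(=O)CCCCCCCCCCCO[Si](c1ccccc1)(c1ccccc1)C(C)(C)C | intermediate
3 | 12-[(tert-butyldiphenylsilyl)oxy]dodecanoic acid | OC(=O)CCCCCCCCCCCO[Si](c1ccccc1)(c1ccccc1)C(C)(C)C | intermediate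
4 | methyl propionate | CCC(=O)OC | starting material
5 | 1-{12-[(tert-butyldiphenylsilyl)oxy]dodecanoyl}imidazole | O=C(CCCCCCCCCCCO[Si](c1ccccc1)(c1ccccc1)C(C)(C)C)n1ccnc1 | intermediate
6 | lithium enolate of methyl propionate (geometry not defined) | [Li+].CC=C([O-])OC | intermediate
7 | methyl 14-[(tert-butyldiphenylsilyl)oxy]-2-methyl-3-oxotetradecanoate (racemic) | COC(=O)C(C)C(=O)CCCCCCCCCCCO[Si](c1ccccc1)(c1ccccc1)C(C)(C)C | intermediate
8 | propionyl chloride | CCC(Cl)=O | starting material
9 | sodium (Z)-enolate of keto ester 7 | [Na+].[O-]/C(CCCCCCCCCCCO[Si](c1ccccc1)(c1ccccc1)C(C)(C)C)=C(/C)C(=O)OC | intermediate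
10 | methyl (Z)-14-[(tert-butyldiphenylsilyl)oxy]-2-methyl-3-(propanoyloxy)tetradec-2-enoate | CCC(=O)O/C(CCCCCCCCCCCO[Si](c1ccccc1)(c1ccccc1)C(C)(C)C)=C(/C)C(=O)OC | intermediate
11 | lithium enolate of the propionate ester of 10 (enolate geometry not defined) | [Li+].CC=C([O-])O/C(CCCCCCCCCCCO[Si](c1ccccc1)(c1ccccc1)C(C)(C)C)=C(/C)C(=O)OC | intermediate
12 | lithium 6-{11-[(tert-butyldiphenylsilyl)oxy]undecyl}-3,5-dimethyl-2-oxo-2H-pyran-4-olate | [Li+].Cc1c([O-])c(C)c(CCCCCCCCCCCO[Si](c2ccccc2)(c2ccccc2)C(C)(C)C)oc1=O | intermediate
13 | 6-{11-[(tert-butyldiphenylsilyl)oxy]undecyl}-4-hydroxy-3,5-dimethyl-2H-pyran-2-one | Cc1c(O)c(C)c(CCCCCCCCCCCO[Si](c2ccccc2)(c2ccccc2)C(C)(C)C)oc1=O | intermediate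
14 | 6-{11-[(tert-butyldiphenylsilyl)oxy]undecyl}-4-hydroxy-2-methoxy-3,5-dimethylpyrylium triflate | COc1[o+]c(CCCCCCCCCCCO[Si](c2ccccc2)(c2ccccc2)C(C)(C)C)c(C)c(O)c1C.[O-]S(=O)(=O)C(F)(F)F | intermediate
15 | 6-{11-[(tert-butyldiphenylsilyl)oxy]undecyl}-2-methoxy-3,5-dimethyl-4H-pyran-4-one | COc1oc(CCCCCCCCCCCO[Si](c2ccccc2)(c2ccccc2)C(C)(C)C)c(C)c(=O)c1C | intermediate
16 | 6-(11-hydroxyundecyl)-2-methoxy-3,5-dimethyl-4H-pyran-4-one | COc1oc(CCCCCCCCCCCO)c(C)c(=O)c1C | intermediate
17 | 11-(6-methoxy-3,5-dimethyl-4-oxo-4H-pyran-2-yl)undecyl acetate | COc1oc(CCCCCCCCCCCOC(C)=O)c(C)c(=O)c1C | target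

Total step count: 7
Longest linear sequence: 7 steps (1 to 17)

**Steps most likely to fail**

1. Step 4 (proposed new method). The ester enolate may fragment by expulsion of the keto ester enolate with loss of methylketene. An allylic proton of the chain may be removed in place of a propionate proton. The liberated methoxide may cleave the enol ester before it is enolised. Fallback, by known chemistry: it sets out from acid 3 and comes back at pyranone 13. Acid 3 is converted as in step 2 into imidazolide 5, which is added to the dianion of commercial methyl 2-methyl-3-oxopentanoate (NaH, then n-BuLi, THF, −78 → 0 °C). Acylation at the terminal carbanion should give the diketo ester methyl 16-[(tert-butyldiphenylsilyl)oxy]-2,4-dimethyl-3,5-dioxohexadecanoate F1 as a mixture of stereoisomers and tautomers. DBU in toluene at 80 °C should then lactonise the enol oxygen of the C5 ketone onto the ester, closing the ring at O1–C2 and giving 13.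

2. Step 3. The sodium chelate may open before acylation, which would place the acyl group trans to the ester and give an enol ester that cannot cyclise. Acylation may also occur at carbon. Fallback: it sets out from keto ester 7 and comes back at enol ester 10 without passing through a new compound (F0). Compound 7 is heated with propionic anhydride and catalytic p-toluenesulfonic acid in toluene at 60 °C. The acyl group is then transferred to the neutral enol and not to a metal enolate. That enol exists only in the intramolecularly hydrogen-bonded form with the hydroxyl cis to CO2Me, so acid-catalysed enol esterification should deliver the Z isomer. The tert-butyldiphenylsilyl ether is expected to tolerate catalytic sulfonic acid in the absence of water or alcohol.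

3. Step 5. The silyl ether may be lost in the strongly acidic, strongly methylating medium, followed by methylation of the freed chain hydroxyl; to a lesser degree methylation may occur at the C4 oxygen. Fallback: it sets out from pyranone 13 and comes back at target 17, with the order of the end-game reversed so that the methylation meets an acetate and no silyl ether. Compound 13 is desilylated with excess Bu4NF in THF followed by acidic work-up to 4-hydroxy-6-(11-hydroxyundecyl)-3,5-dimethyl-2H-pyran-2-one F2. Immobilised Candida antarctica lipase B with vinyl acetate should acetylate only the primary alcohol, giving 11-(4-hydroxy-3,5-dimethyl-2-oxo-2H-pyran-6-yl)undecyl acetate F3. Methyl triflate in CH2Cl2 should then give 6-(11-acetoxyundecyl)-4-hydroxy-2-methoxy-3,5-dimethylpyrylium triflate F4, which aqueous NaHCO3 converts into 17.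

**Further compounds**
F1 | step 4 | methyl 16-[(tert-butyldiphenylsilyl)oxy]-2,4-dimethyl-3,5-dioxohexadecanoate | COC(=O)C(C)C(=O)C(C)C(=O)CCCCCCCCCCCO[Si](c1ccccc1)(c1ccccc1)C(C)(C)C
F0 | step 3 | none | none
F2 | step 5 | 4-hydroxy-6-(11-hydroxyundecyl)-3,5-dimethyl-2H-pyran-2-one | Cc1c(O)c(C)c(CCCCCCCCCCCO)oc1=O
F3 | step 5 | 11-(4-hydroxy-3,5-dimethyl-2-oxo-2H-pyran-6-yl)undecyl acetate | CC(=O)OCCCCCCCCCCCc1oc(=O)c(C)c(O)c1C
F4 | step 5 | 6-(11-acetoxyundecyl)-4-hydroxy-2-methoxy-3,5-dimethylpyrylium triflate | COc1[o+]c(CCCCCCCCCCCOC(C)=O)c(C)c(O)c1C.[O-]S(=O)(=O)C(F)(F)F
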